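**Plan**
1. Retrosynthesis: cut C12–C13 (auxiliary-controlled aldol, then imide closure) and C8=C17 (Wittig); take C2–Cl back to a C2 ketone; cut ring A at C1–C2 and C4–C5 in one step; cut the remaining ring B cyclohexene by a Diels–Alder reaction.
2. Forward: an enantioselective Diels–Alder reaction gives ring B with quaternary C10 and the C9 side chain. Luche reduction gives the C7 β-alcohol, C1 becomes a CH2SO2Ph group, and O7 is esterified with a 2-methylsuccinic half-amide that carries C18, C4, C3 and C2.
3. Enabling feature: in ring B the allylic O7 is 1,3 to C5 across C5=C6, and C1 sits on quaternary C10 next to C5. A [3,3] shift from O7 to C5 therefore brings C2 within reach of the C1 carbanion.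
4. Key event: ester-enolate Claisen rearrangement (C4–C5), then acylation of the sulfonyl carbanion by the amide (C1–C2), in one flask; this closes ring A trans-fused.
5. Stereochemistry: C9/C10 from dienophile geometry and the chiral catalyst; C7 by substrate control; C5 by suprafacial chirality transfer from C7; C4 by enolate geometry and a boat transition state; C2 by α-face hydride attack then SN2 inversion; C12/C13 by the oxazolidinone.
6. End game: allylic oxidation at C8, hydrogenation, methylenation, aldol, imide closure, desilylation.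

Key step: step 9

Remark: positions are named by the labdane numbering of the target (C1–C20, C18 = the CH2OH carbon); β is the face of the C10 methyl group.
Remark: the sense of induction of the chromium catalyst in step 2 is assumed; if it is the opposite, the (S,S)-ligand is used.
Remark: acid 14 is used as the racemate because its stereocentre becomes the planar enolate carbon in step 9.

**Step 1**
Reactants: 1 3-(benzyloxy)propanal; 2 2-(triphenylphosphoranylidene)propanal
Product: 3 (E)-5-(benzyloxy)-2-methylpent-2-enal
Conditions: toluene, 90 °C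
Reagents that add atoms: none
Why: Wittig olefination with a stabilised formyl ylide gives the trisubstituted (E)-enal, so that CHO and the CH2CH2OBn chain are trans.

**Step 2**
Reactants: 3 (E)-5-(benzyloxy)-2-methylpent-2-enal; 4 (E)-3-(tert-butyldimethylsilyloxy)-N,N-dimethylbuta-1,3-dien-1-amine
Product: 7 4-(hydroxymethyl)-4-methyl-5-[2-(benzyloxy)ethyl]cyclohex-2-en-1-one (hydroxymethyl trans to the side chain), via cycloadduct aldehyde 5 (not isolated), via cycloadduct alcohol 6 (not isolated)
Conditions: (salen)CrSbF6 [salen = dianion of (R,R)-N,N′-bis(3,5-di-tert-butylsalicylidene)cyclohexane-1,2-diamine], 5 mol %, 4 Å molecular sieves, CH2Cl2, −40 °C; then LiAlH4, Et2O, −78 °C; then aqueous HF, MeCN, 0 °C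
Reagents that add atoms: none
Why: Catalytic enantioselective Diels–Alder reaction of a 1-amino-3-siloxy diene with an α-substituted enal bound to the chiral chromium Lewis acid, in which the CH2 terminus of the diene joins the β-carbon (C9) and the aminated terminus joins the α-carbon (C10), the (E)-geometry of 3 places the C10 methyl cis to the C9 chain and the catalyst sets the absolute configuration, after which hydride reduction of the aldehyde and acid-induced enol ether hydrolysis with β-elimination of dimethylamine give the enone.

**Step 3**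
Reactants: 7 4-(hydroxymethyl)-4-methyl-5-[2-(benzyloxy)ethyl]cyclohex-2-en-1-one
Product: 8 4-(iodomethyl)-4-methyl-5-[2-(benzyloxy)ethyl]cyclohex-2-en-1-one
Conditions: PPh3, I2, imidazole, toluene, 80 °C
Reagents that add atoms: iodine, II
Why: Appel-type iodination of the primary neopentyl alcohol through its alkoxyphosphonium salt; no stereocentre is touched.

**Step 4**
Reactants: 8 4-(iodomethyl)-4-methyl-5-[2-(benzyloxy)ethyl]cyclohex-2-en-1-one
Product: 9 4-(iodomethyl)-4-methyl-5-[2-(benzyloxy)ethyl]cyclohex-2-en-1-ol (C7 hydroxyl β)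
Conditions: NaBH4, CeCl3·7H2O, MeOH, −78 °C
Reagents that add atoms: none
Why: Luche 1,2-reduction in which hydride attacks the carbonyl axially from the α face, away from the axial C10 methyl, to give the pseudo-equatorial C7 β-alcohol cis to the equatorial C9 chain (the carvone to cis-carveol pattern).

**Step 5**
Reactants: 9 4-(iodomethyl)-4-methyl-5-[2-(benzyloxy)ethyl]cyclohex-2-en-1-ol
Product: 10 4-methyl-4-[(phenylsulfanyl)methyl]-5-[2-(benzyloxy)ethyl]cyclohex-2-en-1-ol
Conditions: PhSNa, DMF, 80 °C
Reagents that add atoms: sodium benzenethiolate, [Na+].[S-]c1ccccc1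
Why: SN2 displacement of the primary iodide by the highly nucleophilic thiolate, which tolerates the neopentyl position (no β-hydrogen, hence no elimination) and the free alcohol.

**Step 6**
Reactants: 10 4-methyl-4-[(phenylsulfanyl)methyl]-5-[2-(benzyloxy)ethyl]cyclohex-2-en-1-ol
Product: 11 4-methyl-4-[(phenylsulfonyl)methyl]-5-[2-(benzyloxy)ethyl]cyclohex-2-en-1-ol
Conditions: 30 % aqueous H2O2, (NH4)6Mo7O24·4H2O (5 mol %), EtOH, 0 °C to rt
Reagents that add atoms: hydrogen peroxide, OO
Why: Molybdate-catalysed sulfide-to-sulfone oxidation, which is much faster than epoxidation of the disubstituted ring alkene.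

**Step 7**
Reactants: 12 methylsuccinic anhydride; 13 morpholine
Product: 14 2-methyl-4-(morpholin-4-yl)-4-oxobutanoic acid
Conditions: THF, 0 °C to rt; crystallisation from the minor regioisomer
Reagents that add atoms: none
Why: Aminolysis of the cyclic anhydride at the less hindered carbonyl (next to CH2) leaves the free acid next to the methyl-bearing carbon, the future C18 and C4.

**Step 8**
Reactants: 11 4-methyl-4-[(phenylsulfonyl)methyl]-5-[2-(benzyloxy)ethyl]cyclohex-2-en-1-ol; 14 2-methyl-4-(morpholin-4-yl)-4-oxobutanoic acid
Product: 15 C7 β-ester of 11 with acid 14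
Conditions: DCC, DMAP (cat.), CH2Cl2, 0 °C to rt
Reagents that add atoms: none
Why: Steglich esterification through the acylpyridinium ion acylates the secondary allylic alcohol with retention at C7.

**Step 9**
Reactants: 15 C7 β-ester of 11 with acid 14
Product: 17 trans-decalin β-keto sulfone carboxylic acid, via Claisen-rearranged acid 16 (not isolated)
Conditions: LDA (2.5 equiv), THF (0.01 M), −78 °C, then warm to 45 °C; aqueous HCl work-up
Reagents that add atoms: none
Why: Proposed new method: double deprotonation gives the sulfonyl carbanion at C1 and the lithium ester enolate at C4, whose amide arm is held syn to O–Li by internal coordination of the morpholine amide carbonyl (seven-membered chelate); on warming, the enolate undergoes a suprafacial [3,3] ester-enolate Claisen rearrangement (closest known types: lithium-enolate and Ireland–Claisen rearrangements of cyclohex-2-enyl esters) that moves the quaternary carbon from O7 to C5 and puts the amide carbonyl (C2) six atoms from the waiting carbanion. The carbanion then adds to that carbonyl in a 6-exo-trig acyl substitution (closest known type: acylation of α-sulfonyl carbanions by tertiary amides), closing ring A as a chair through two equatorial bonds, hence trans-fused; the [3,3] shift itself closes no ring, and the tetrahedral intermediate releases morpholine on work-up. C5 is set by chirality transfer from the C7 β-oxygen (new bond on the β face, H-5 α). C4 is set by the enolate geometry (arm syn to O–Li) passing through the boat transition state that keeps the enolate oxygens away from the axial C9 chain, which places the methyl β (axial) and the carboxyl α (equatorial); C1 is epimerisable and is removed in step 10. The step needs enolisation α to the ester and not α to the amide (the ester C–H is about five pKa units more acidic), rearrangement before acylation (before the shift the carbanion reaches the amide only through a ten-membered ring, and dilution suppresses the intermolecular path), and no elimination (neither carbanion has a β leaving group, and the enolised ester is not an electrophile).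

**Step 10**
Reactants: 17 trans-decalin β-keto sulfone carboxylic acid
Product: 18 trans-decalin 2-oxo-18-carboxylic acid
Conditions: SmI2 (excess), THF/MeOH, −78 °C
Reagents that add atoms: none
Why: Reductive desulfonylation of the β-keto sulfone by single-electron transfer to the ketone, loss of sulfinate and protonation of the samarium enolate leaves C1 as CH2 without touching the isolated alkene.

**Step 11**
Reactants: 18 trans-decalin 2-oxo-18-carboxylic acid
Product: 19 2β,18-diol
Conditions: LiAlH4, THF, 0 °C to reflux
Reagents that add atoms: none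
Why: Hydride reduction of the acid to C18–OH and of the C2 ketone, where hydride comes from the α face because the β (axial) trajectory is blocked by the syn-axial C10 and C4 methyl groups, giving the axial 2β-alcohol.

**Step 12**
Reactants: 19 2β,18-diol
Product: 20 18-O-TBS 2β-alcohol
Conditions: TBSCl, imidazole, CH2Cl2, 0 °C
Reagents that add atoms: tert-butyldimethylsilyl chloride, CC(C)(C)[Si](C)(C)Cl
Why: Silylation is selective for the primary C18 hydroxyl over the axial C2 hydroxyl, which is hindered by two 1,3-diaxial methyl groups.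

**Step 13**
Reactants: 20 18-O-TBS 2β-alcohol
Product: 21 18-O-TBS 2α-chloride
Conditions: PPh3, CCl4, 1,2-dichloroethane, 60 °C
Reagents that add atoms: tetrachloromethane, ClC(Cl)(Cl)Cl
Why: Appel chlorination, in which chloride attacks the axial alkoxyphosphonium ion from the open α face with SN2 inversion to give the equatorial 2α-chloride.

**Step 14**
Reactants: 21 18-O-TBS 2α-chloride
Product: 22 6-en-8-one
Conditions: CrO3, 3,5-dimethylpyrazole, CH2Cl2, −20 °C
Reagents that add atoms: chromium trioxide, O=[Cr](=O)=O
Why: Allylic oxidation by the chromium trioxide–pyrazole complex at the accessible C8 methylene (the other allylic position, C5–H, lies between two quaternary carbons) gives the C6=C7–C8=O enone, as in the oxidation of Δ5-steroids to 7-ketones.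

**Step 15**
Reactants: 22 6-en-8-one
Product: 23 saturated 8-ketone 12-alcohol
Conditions: H2 (1 atm), Pd/C, EtOAc, rt
Reagents that add atoms: none
Why: Heterogeneous hydrogenation saturates the enone C=C and cleaves the benzyl ether while the secondary chloride and silyl ether persist, and C9 keeps its equatorial side chain, the thermodynamic configuration next to the ketone.

**Step 16**
Reactants: 23 saturated 8-ketone 12-alcohol
Product: 24 8(17)-ene 12-alcohol
Conditions: Ph3PCH3Br (4 equiv), KOtBu (3.8 equiv), toluene, 80 °C
Reagents that add atoms: methyltriphenylphosphonium bromide, C[P+](c1ccccc1)(c1ccccc1)c1ccccc1.[Br-]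
Why: Wittig methylenation of the hindered C8 ketone with excess non-stabilised ylide, which tolerates the free C12 hydroxyl as its alkoxide.

**Step 17**
Reactants: 24 8(17)-ene 12-alcohol
Product: 25 12-aldehyde
Conditions: 1,1,1-triacetoxy-1,1-dihydro-1,2-benziodoxol-3(1H)-one, CH2Cl2, rt
Reagents that add atoms: none
Why: Dess–Martin oxidation of the primary alcohol stops at the aldehyde under neutral conditions that leave the exocyclic alkene and the chloride untouched.

**Step 18**
Reactants: 26 3-cyanopropanoic acid; 27 (R)-4-benzyloxazolidin-2-one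
Product: 28 (R)-4-benzyl-3-(3-cyanopropanoyl)oxazolidin-2-one
Conditions: pivaloyl chloride, Et3N, LiCl, THF, −20 °C to rt
Reagents that add atoms: none
Why: N-Acylation of the oxazolidinone by the mixed pivalic anhydride under LiCl/Et3N activation needs no strong base, and the nitrile is inert.

**Step 19**
Reactants: 25 12-aldehyde; 28 (R)-4-benzyl-3-(3-cyanopropanoyl)oxazolidin-2-one
Product: 29 syn-aldol adduct
Conditions: Bu2BOTf, iPr2NEt, CH2Cl2, −78 to 0 °C; pH 7 buffer, MeOH
Reagents that add atoms: none
Why: Evans syn-aldol reaction through the (Z)-boron enolate and a chair Zimmerman–Traxler transition state, in which the (R)-benzyl auxiliary shields one enolate face and sets C12 and C13 in the syn relationship and absolute sense of the target.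

**Step 20**
Reactants: 29 syn-aldol adduct
Product: 31 18-O-TBS succinimide, via primary amide 30 (not isolated)
Conditions: PtH(PMe2OH)(PMe2O)2H (5 mol %), EtOH/H2O 4:1, 75 °C; then Et3N, rt
Reagents that add atoms: water, O
Why: Platinum-catalysed neutral hydration of the nitrile gives the primary amide, whose nitrogen attacks the activated N-acyloxazolidinone carbonyl (5-exo-trig acyl transfer) to close the succinimide and release the auxiliary without epimerising C13.

**Step 21**
Reactants: 31 18-O-TBS succinimide
Product: 32 Haterumaimide J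
Conditions: HF·pyridine, THF, 0 °C to rt
Reagents that add atoms: none
Why: Fluoride cleavage of the primary silyl ether under mildly acidic conditions leaves the imide, the β-hydroxy imide stereocentres, the chloride and the exocyclic alkene intact.

**Compound list**
1 | 3-(benzyloxy)propanal | O=CCCOCc1ccccc1 | starting material
2 | 2-(triphenylphosphoranylidene)propanal | CC(C=O)=P(c1ccccc1)(c1ccccc1)c1ccccc1 | starting material
3 | (E)-5-(benzyloxy)-2-methylpent-2-enal | O=C/C(C)=C/CCOCc1ccccc1 | intermediate
4 | (E)-3-(tert-butyldimethylsilyloxy)-N,N-dimethylbuta-1,3-dien-1-amine | C=C(O[Si](C)(C)C(C)(C)C)/C=C/N(C)C | starting material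
5 | cycloadduct aldehyde (not isolated): 2-[2-(benzyloxy)ethyl]-4-(tert-butyldimethylsilyloxy)-6-(dimethylamino)-1-methylcyclohex-4-ene-1-carbaldehyde; formyl trans to the side chain, methyl cis to it; amine-bearing carbon as a mixture | O=C[C@]1(C)[C@@H](CCOCc2ccccc2)CC(O[Si](C)(C)C(C)(C)C)=CC1N(C)C | intermediate
6 | cycloadduct alcohol (not isolated): the primary alcohol from 5 | OC[C@]1(C)[C@@H](CCOCc2ccccc2)CC(O[Si](C)(C)C(C)(C)C)=CC1N(C)C | intermediate
7 | 4-(hydroxymethyl)-4-methyl-5-[2-(benzyloxy)ethyl]cyclohex-2-en-1-one; ring B with C7 ketone, C5=C6, C10 methyl cis to the C9 side chain, hydroxymethyl (C1) trans to it; C9 and C10 as in the target | OC[C@]1(C)[C@@H](CCOCc2ccccc2)CC(=O)C=C1 | intermediate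
8 | 4-(iodomethyl)-4-methyl-5-[2-(benzyloxy)ethyl]cyclohex-2-en-1-one; same configuration as 7 | IC[C@]1(C)[C@@H](CCOCc2ccccc2)CC(=O)C=C1 | intermediate
9 | 4-(iodomethyl)-4-methyl-5-[2-(benzyloxy)ethyl]cyclohex-2-en-1-ol; C7 hydroxyl β, cis to the C9 side chain and the C10 methyl | IC[C@]1(C)[C@@H](CCOCc2ccccc2)C[C@@H](O)C=C1 | intermediate
10 | 4-methyl-4-[(phenylsulfanyl)methyl]-5-[2-(benzyloxy)ethyl]cyclohex-2-en-1-ol; configuration as 9 | c1ccccc1SC[C@]1(C)[C@@H](CCOCc2ccccc2)C[C@@H](O)C=C1 | intermediate
11 | 4-methyl-4-[(phenylsulfonyl)methyl]-5-[2-(benzyloxy)ethyl]cyclohex-2-en-1-ol; configuration as 9 | O=S(=O)(c1ccccc1)C[C@]1(C)[C@@H](CCOCc2ccccc2)C[C@@H](O)C=C1 | intermediate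
12 | methylsuccinic anhydride (3-methyloxolane-2,5-dione), racemic | CC1CC(=O)OC1=O | starting material
13 | morpholine | C1COCCN1 | starting material
14 | 2-methyl-4-(morpholin-4-yl)-4-oxobutanoic acid, racemic | CC(CC(=O)N1CCOCC1)C(=O)O | intermediate
15 | C7 β-ester of 11 with 14; both epimers at the acid α-carbon | O=S(=O)(c1ccccc1)C[C@]1(C)[C@@H](CCOCc2ccccc2)C[C@@H](OC(=O)C(C)CC(=O)N2CCOCC2)C=C1 | intermediate
16 | Claisen-rearranged acid (not isolated, formed as its dilithio salt, drawn neutral): ring B cyclohex-6-ene with C5 bearing the quaternary C4 (β-face bond, H-5 α; C4 carries methyl, CO2H and CH2C(O)-morpholine), C10 carrying methyl (β) and CH2SO2Ph (α) | C1C=C[C@@H]([C@](C)(C(=O)O)CC(=O)N2CCOCC2)[C@](C)(CS(=O)(=O)c2ccccc2)[C@H]1CCOCc1ccccc1 | intermediate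
17 | trans-decalin β-keto sulfone acid: C1 phenylsulfonyl (epimers), C2 ketone, C4 β-methyl and α-CO2H, H-5 α, C6=C7, 9β-CH2CH2OBn, 10β-methyl | C1C=C[C@H]2[C@](C)(C(=O)O)CC(=O)C(S(=O)(=O)c3ccccc3)[C@]2(C)[C@H]1CCOCc1ccccc1 | intermediate
18 | trans-decalin 2-oxo-18-carboxylic acid: as 17 with C1 = CH2 | C1C=C[C@H]2[C@](C)(C(=O)O)CC(=O)C[C@]2(C)[C@H]1CCOCc1ccccc1 | intermediate
19 | 2β,18-diol: axial 2β-OH, 4α-CH2OH, C6=C7, 9β-CH2CH2OBn | C1C=C[C@H]2[C@](C)(CO)C[C@@H](O)C[C@]2(C)[C@H]1CCOCc1ccccc1 | intermediate
20 | 18-O-TBS 2β-alcohol | C1C=C[C@H]2[C@](C)(CO[Si](C)(C)C(C)(C)C)C[C@@H](O)C[C@]2(C)[C@H]1CCOCc1ccccc1 | intermediate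
21 | 18-O-TBS 2α-chloride (equatorial chloride), C6=C7 | C1C=C[C@H]2[C@](C)(CO[Si](C)(C)C(C)(C)C)C[C@H](Cl)C[C@]2(C)[C@H]1CCOCc1ccccc1 | intermediate
22 | 6-en-8-one: as 21 with C8 ketone conjugated to C6=C7 | O=C1C=C[C@H]2[C@](C)(CO[Si](C)(C)C(C)(C)C)C[C@H](Cl)C[C@]2(C)[C@H]1CCOCc1ccccc1 | intermediate
23 | saturated 8-ketone with free C12 hydroxyl (9β-CH2CH2OH) | O=C1CC[C@H]2[C@](C)(CO[Si](C)(C)C(C)(C)C)C[C@H](Cl)C[C@]2(C)[C@H]1CCO | intermediate
24 | 8(17)-ene 12-alcohol (exocyclic methylene at C8) | C=C1CC[C@H]2[C@](C)(CO[Si](C)(C)C(C)(C)C)C[C@H](Cl)C[C@]2(C)[C@H]1CCO | intermediate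
25 | 12-aldehyde (9β-CH2CHO) | C=C1CC[C@H]2[C@](C)(CO[Si](C)(C)C(C)(C)C)C[C@H](Cl)C[C@]2(C)[C@H]1CC=O | intermediate
26 | 3-cyanopropanoic acid | N#CCCC(=O)O | starting material
27 | (R)-4-benzyloxazolidin-2-one | O=C1N[C@H](Cc2ccccc2)CO1 | starting material
28 | (R)-4-benzyl-3-(3-cyanopropanoyl)oxazolidin-2-one | N#CCCC(=O)N1[C@H](Cc2ccccc2)COC1=O | intermediate
29 | syn-aldol adduct: C12 hydroxyl and C13 cyanomethyl as in the target, C16 carbonyl on the (R)-benzyloxazolidinone | C=C1CC[C@H]2[C@](C)(CO[Si](C)(C)C(C)(C)C)C[C@H](Cl)C[C@]2(C)[C@H]1C[C@H](O)[C@@H](CC#N)C(=O)N1[C@H](Cc2ccccc2)COC1=O | intermediate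
30 | primary amide from 29 (not isolated) | C=C1CC[C@H]2[C@](C)(CO[Si](C)(C)C(C)(C)C)C[C@H](Cl)C[C@]2(C)[C@H]1C[C@H](O)[C@@H](CC(N)=O)C(=O)N1[C@H](Cc2ccccc2)COC1=O | intermediate
31 | 18-O-TBS ether of Haterumaimide J | C=C1CC[C@H]2[C@](C)(CO[Si](C)(C)C(C)(C)C)C[C@H](Cl)C[C@]2(C)[C@H]1C[C@H](O)[C@H]1CC(=O)NC1=O | intermediate
32 | Haterumaimide J | C=C1CC[C@H]2[C@](C)(CO)C[C@H](Cl)C[C@]2(C)[C@H]1C[C@H](O)[C@H]1CC(=O)NC1=O | target

**Count**
Total steps: 21. Longest linear sequence: 19 (steps 1–6, 8–17, 19–21; steps 7 and 18 are side branches).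

**Steps most likely to fail**

Step 9 (Proposed new method). The lithium enolate may fragment to a ketene and the C7 alkoxide faster than it rearranges. Enolisation may give the wrong enolate geometry, which would lose control of C4. The carbanion may acylate between molecules. The fallback sets out from 9 and returns at 18. Iodo alcohol 9 is esterified with acid 14 (DCC, DMAP) to the iodo ester F1. Ireland–Claisen rearrangement of its silyl ketene acetal (LDA, TMSCl, THF with DMPU, −78 to 60 °C, acid work-up; a chiral lithium amide with enantiopure 14 if geometry control is needed) gives the iodo acid F2, which is isolated so that the C4 configuration can be checked. Its sodium carboxylate is treated with t-BuLi (Et2O, −78 °C); iodine–lithium exchange and acylation of the primary alkyllithium by the morpholine amide (Parham-type cyclisation) give keto acid 18. Steps 5, 6 and 10 are then not needed.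

Step 13. E2 elimination of the axial alkoxyphosphonium ion (antiperiplanar axial hydrogens at C1 and C3) may compete with substitution. The fallback sets out from 20 and returns at 21. Dess–Martin oxidation of 20 gives the 2-ketone F3. Equilibrating Meerwein–Ponndorf–Verley reduction (Al(OiPr)3, iPrOH, reflux) gives the thermodynamic equatorial 2α-alcohol F4. Treatment with SOCl2 in dioxane without base lets the chlorosulfite collapse with retention (SNi), as known for equatorial steroidal alcohols, and gives 21 without a backside attack.

Step 2. The trisubstituted enal may react slowly or with poor facial selectivity at the chromium catalyst. The fallback sets out from 3 and returns at 7. Enal 3 and 2-(triisopropylsilyloxy)buta-1,3-diene react under a chiral oxazaborolidinium triflimide Lewis acid (CH2Cl2, −78 °C) to give the silyl enol ether aldehyde F5, with the silyloxy carbon para to the formyl-bearing carbon. NaBH4 reduction gives the silyl enol ether alcohol F6. Saegusa oxidation (Pd(OAc)2, MeCN) of the regiodefined silyl enol ether then gives enone 7.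

**Further compounds**
F1 | step 9 | C7 β-ester of iodo alcohol 9 with acid 14 | IC[C@]1(C)[C@@H](CCOCc2ccccc2)C[C@@H](OC(=O)C(C)CC(=O)N2CCOCC2)C=C1
F2 | step 9 | Claisen-rearranged iodo acid (as 16 with CH2I in place of CH2SO2Ph) | C1C=C[C@@H]([C@](C)(C(=O)O)CC(=O)N2CCOCC2)[C@](C)(CI)[C@H]1CCOCc1ccccc1
F3 | step 13 | 18-O-TBS 2-ketone | C1C=C[C@H]2[C@](C)(CO[Si](C)(C)C(C)(C)C)CC(=O)C[C@]2(C)[C@H]1CCOCc1ccccc1
F4 | step 13 | 18-O-TBS 2α-alcohol (equatorial) | C1C=C[C@H]2[C@](C)(CO[Si](C)(C)C(C)(C)C)C[C@H](O)C[C@]2(C)[C@H]1CCOCc1ccccc1
F5 | step 2 | 1-methyl-2-[2-(benzyloxy)ethyl]-4-(triisopropylsilyloxy)cyclohex-3-ene-1-carbaldehyde (formyl trans to the side chain) | O=C[C@]1(C)[C@@H](CCOCc2ccccc2)CC(O[Si](C(C)C)(C(C)C)C(C)C)=CC1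
F6 | step 2 | the primary alcohol from F5 | OC[C@]1(C)[C@@H](CCOCc2ccccc2)CC(O[Si](C(C)C)(C(C)C)C(C)C)=CC1
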